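**Assumption:** 13 is planar and achiral (no stereocentre, no stereogenic axis), so "single enantiomer" sets no stereochemical task and the route contains no stereoselective step.

## Analysis of the target

The target 13 is 3,4,7-tribromo-2-chloro-1H-indole: a benzo-fused pyrrole with Cl on C2, Br on C3, Br on C4 and C7, and only N1–H, C5–H and C6–H unsubstituted. It has no stereocentre, so the whole problem is one of regiochemistry. The feature to which the strategy is tied is the N1–C2(Cl)=C3(Br)–C3a unit of the pyrrole ring: chlorine sits on the carbon bonded to N1 and bromine on the carbon bonded to C3a, which is the pattern left by anti addition of nitrogen and Br+ across a 1-chloroalkyne. Placing two different halogens on C2 and C3 by electrophilic halogenation of an indole is unreliable, because both halogenations start at C3 and the second passes through a 3,3-dihalo-3H-indole in which either halogen can shift to C2. The C4/C7 bromines cannot be introduced on an indole (with C3 blocked, halogenation goes to C5 and C6), so they must come in with the benzene building block, flanking the future ring-fusion carbons C3a and C7a. The three C–Br bonds rule out Pd(0)/Ni(0) catalysis, alkyllithium reagents and dissolving metals throughout. The N–H 2-haloindole is sensitive to acid (C3 protonation, then hydrolysis or oligomerisation) and to light, so it should be set free last, under basic, non-reducing conditions.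

## Retrosynthetic reasoning

**13 ⇒ 12 (N1–S bond).** The free N–H is unmasked last from the N-methylsulfonyl indole 12. The sulfonyl group deactivates the benzene ring towards electrophilic bromine, offers nitrogen as the only internal nucleophile, and leaves easily from a tetrahaloindole because the indolide is a good leaving group. The forward reaction only has to break N–S under mild base without touching C–Cl or C–Br.

**12 ⇒ 9 + 10 (N1–C2 and C3–Br, key disconnection).** Both bonds are cut at once, which opens the pyrrole ring to the 2-(chloroethynyl)sulfonanilide 9 and electrophilic bromine from 10. The cut is made here because the alkyne carbons of 9 are already differentiated: the chlorine-bearing terminus can only become C2 and the aryl-bearing carbon can only become C3. The Cl/Br regiochemistry is therefore written into the connectivity of 9 and no longer depends on competing rates of halogenation or halogen shifts. The forward reaction must deliver Br+ to the alkyne and close the ring through nitrogen in the 5-endo-dig mode.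

**9 ⇒ 6 + 7 (C(sp)–Cl).** The chlorine on the alkyne terminus is traced back to the terminal alkyne 6 and electrophilic chlorine from 7. Chlorine is introduced on an acetylide carbon, where there is no regiochemical choice. The forward reaction needs a base that deprotonates N–H and C≡C–H but does not exchange aryl bromides.

**6 ⇒ 3 + 4 (C≡C).** The alkyne is cut to the aldehyde 3 and the one-carbon diazophosphonate reagent 4. This avoids a Sonogashira coupling, which could not distinguish a coupling site from the two aryl bromides. The forward reaction is a one-carbon homologation under mild carbonate conditions.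

**3 ⇒ 1 + 2 (C7a–N).** The aryl C–N bond is cut to the fluoroaldehyde 1 and the sulfonamide 2. Compound 1, a catalogue building block, already holds both bromines in the right places: its C3–Br (next to C–F) becomes C7–Br and its C6–Br (next to C–CHO) becomes C4–Br. The formyl group activates the ortho fluoride for substitution and then serves as the alkyne precursor, and the sulfonamide enters as the nucleophile, so protection costs no separate step.

## Alternatives that were turned down

**Alternative 1:** Textbook route, cutting only C2–Cl and C3–Br of an intact indole.
- Forward: a Bartoli reaction of the corresponding 2,5-dibrominated nitroarene with a vinyl Grignard reagent would give 4,7-dibromo-1H-indole A1; 10 would brominate C3 to 3,4,7-tribromo-1H-indole A2; 7 would then have to chlorinate C2.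
- Turned down: the chlorination of A2 starts at C3, the most nucleophilic carbon, and gives racemic 3,4,7-tribromo-3-chloro-3H-indole A3. A3 can rearomatise only by a 1,2-halogen shift to C2, and bromine, the better bridging and migrating group, is expected to move. That leads to the 2-bromo-3-chloro constitutional isomer of 13, which has the same mass and nearly the same polarity. Reversing the order needs a C2-selective chlorination of A1, for which the indole offers no electronic basis. The Bartoli step also uses three equivalents of Grignard reagent on a substrate with two C–Br bonds.

**Alternative 2:** Lactam route, cutting N1–C2 as an amide bond and C2–Cl as an amide carbonyl.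
- Forward: Sandmeyer isatin synthesis on the 2,5-dibrominated aniline would give 4,7-dibromoindoline-2,3-dione A4; Wolff–Kishner reduction would give 4,7-dibromoindolin-2-one A5; deoxychlorination with a phosphorus(V) oxychloride would give 4,7-dibromo-2-chloro-1H-indole A6; bromination with 10 at C3 would give the target.
- Turned down: the regiochemistry is sound, but it takes about five steps, all of them functional-group changes, and the three pyrrole-ring events (ring closure, Cl, Br) are spread over separate operations. The isatin closure is an electrophilic substitution on a doubly deactivated ring. The deoxychlorination would generate the N–H 2-chloroindole A6 in hot acid, the conditions under which it is protonated at C3 and hydrolyses or self-condenses.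

**Alternative 3:** Nitrene route, cutting N1–C2 with a halogen migration.
- Forward: Cadogan–Sundberg deoxygenative cyclisation of 1,4-dibromo-2-(2-bromo-2-chloroethenyl)-3-nitrobenzene A7 (E/Z mixture) with a trialkyl phosphite would give racemic 2,4,7-tribromo-2-chloro-2H-indole A8. A8 would then need a [1,5]-shift of bromine, and not chlorine, from C2 to C3, followed by tautomerisation.
- Turned down: it needs no protecting group, but two things are unproven in one step. The Br-over-Cl migration rests only on relative C–X bond strengths, and C2 of A8 is an N,Br,Cl-substituted carbon that can ionise instead. Hot phosphite is also expected to attack the gem-dihaloalkene and the C–Br bonds. The nitroaldehyde needed for A7 has no short, regiodefined access.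

Key step: step 4

## Route

**Step 1**
Reactants: 1 3,6-dibromo-2-fluorobenzaldehyde; 2 methanesulfonamide
Product: 3 N-(3,6-dibromo-2-formylphenyl)methanesulfonamide
Conditions: 2 (1.5 equiv), K2CO3 (2.5 equiv), DMSO, 90 °C; then 1 M HCl
Reagents that add atoms: methanesulfonamide, CS(N)(=O)=O
Why: SNAr (addition–elimination) at the C–F carbon activated by the ortho formyl group; fluoride leaves far faster than the bromide that is also ortho to the formyl group because addition is rate-limiting, and the product is held as its sulfonamide anion, which protects it from a second arylation.

**Step 2**
Reactants: 3 N-(3,6-dibromo-2-formylphenyl)methanesulfonamide; 4 dimethyl (1-diazo-2-oxopropyl)phosphonate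
Product: 6 N-(3,6-dibromo-2-ethynylphenyl)methanesulfonamide, via diazoalkene 5 (not isolated)
Conditions: 4 (1.5 equiv), K2CO3 (3 equiv), MeOH, 0 °C to rt; aq. NH4Cl
Reagents that add atoms: dimethyl (1-diazo-2-oxopropyl)phosphonate, CC(=O)C(=[N+]=[N-])P(=O)(OC)OC
Why: Ohira–Bestmann variant of the Seyferth–Gilbert homologation: methanolysis of 4 releases the diazomethylphosphonate anion, Horner–Wadsworth–Emmons-type olefination gives the diazoalkene 5, and loss of N2 with 1,2-hydrogen shift gives the terminal alkyne; carbonate in methanol touches neither the aryl bromides nor the sulfonamide.

**Step 3**
Reactants: 6 N-(3,6-dibromo-2-ethynylphenyl)methanesulfonamide; 7 N-chlorosuccinimide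
Product: 9 N-[3,6-dibromo-2-(chloroethynyl)phenyl]methanesulfonamide, via dilithio dianion 8 (not isolated)
Conditions: LiHMDS (2.2 equiv), THF, −78 °C; NCS (1.05 equiv), −78 to −40 °C; aq. NH4Cl/Na2S2O3 at −40 °C
Reagents that add atoms: N-chlorosuccinimide, ClN1C(=O)CCC1=O
Why: Electrophilic chlorination of a metal acetylide: the hindered lithium amide removes N–H and C≡C–H without bromine–lithium exchange, the acetylide carbon of 8 is the most nucleophilic site towards NCS, and the cold quench returns the N–H before the anion can add to the new chloroalkyne.

**Step 4**
Reactants: 9 N-[3,6-dibromo-2-(chloroethynyl)phenyl]methanesulfonamide; 10 N-bromosuccinimide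
Product: 12 3,4,7-tribromo-2-chloro-1-(methylsulfonyl)-1H-indole, via bromirenium ion 11 (not isolated)
Conditions: NBS (1.1 equiv), K2CO3 (1.2 equiv), MeCN, 0 °C to rt, dark; aq. Na2S2O3
Reagents that add atoms: N-bromosuccinimide, BrN1C(=O)CCC1=O
Why: Proposed new method: 10 transfers Br+ to the chloroalkyne of the potassium salt of 9 to give the bromirenium ion 11, which the sulfonamide nitrogen opens anti at the chlorine-bearing carbon, so that N1–C2 and C3–Br form in one event and the alkyne chlorine becomes C2–Cl. The closest known reaction types are the 5-endo-dig iodo- and bromocyclisation of N-sulfonyl-2-alkynylanilines to 3-haloindoles and the base-promoted 5-endo-dig closure of 2-(haloethynyl)sulfonanilides to 2-haloindoles; what has not been shown is the halonium-triggered closure on a 1-haloalkyne. The pyrrole ring closes in the 5-endo-dig mode, and the 4-exo-dig alternative at the aryl-bearing carbon would give a benzazete and is out of reach, so ring size alone decides which alkyne carbon receives nitrogen. No stereocentre is formed; the anti addition only places N1 and Br trans across C2=C3, as the ring requires. The chlorine lone pair stabilises the positive charge building up on the attacked carbon, which offsets the usual preference of a haloalkyne for attack at the remote carbon. The selectivity needed is alkyne over arene bromination, and the benzene ring, carrying two bromines and a sulfonamide nitrogen, is switched off towards NBS, while the product has no nucleophilic position left. If the sulfonamide anion adds to the alkyne before bromine transfer, the resulting C3-unsubstituted N-sulfonylindole should still be brominated at C3 by the same reagent, so both orders of events lead to 12. The placement of Cl against Br is fixed by the connectivity of 9 and does not depend on relative rates.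

**Step 5**
Reactants: 12 3,4,7-tribromo-2-chloro-1-(methylsulfonyl)-1H-indole
Product: 13 3,4,7-tribromo-2-chloro-1H-indole
Conditions: KOH (3 equiv), THF/H2O (4:1), rt, dark; aq. NH4Cl to pH 7–8
Reagents that add atoms: none
Why: Base-induced cleavage of the sulfonamide N–S bond (hydroxide attack at sulfur or E1cB loss of sulfene), made easy by the tetrahaloindolide leaving group and the peri strain between N-sulfonyl, C2–Cl and C7–Br; aryl and vinyl halides do not react with hydroxide at rt, and the near-neutral work-up avoids the acid to which the N–H 2-chloroindole is sensitive.

## Compound list

1 | 3,6-dibromo-2-fluorobenzaldehyde | O=Cc1c(F)c(Br)ccc1Br | starting material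
2 | methanesulfonamide | CS(N)(=O)=O | starting material
3 | N-(3,6-dibromo-2-formylphenyl)methanesulfonamide | CS(=O)(=O)Nc1c(Br)ccc(Br)c1C=O | intermediate
4 | dimethyl (1-diazo-2-oxopropyl)phosphonate | CC(=O)C(=[N+]=[N-])P(=O)(OC)OC | starting material
5 | N-[3,6-dibromo-2-(2-diazoethenyl)phenyl]methanesulfonamide (diazoalkene, not isolated) | CS(=O)(=O)Nc1c(Br)ccc(Br)c1C=C=[N+]=[N-] | intermediate
6 | N-(3,6-dibromo-2-ethynylphenyl)methanesulfonamide | CS(=O)(=O)Nc1c(Br)ccc(Br)c1C#C | intermediate
7 | N-chlorosuccinimide | ClN1C(=O)CCC1=O | starting material
8 | dilithium salt of 6 (N-lithio sulfonamide, lithium acetylide; not isolated) | [Li+].[Li+].CS(=O)(=O)[N-]c1c(Br)ccc(Br)c1C#[C-] | intermediate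
9 | N-[3,6-dibromo-2-(chloroethynyl)phenyl]methanesulfonamide | CS(=O)(=O)Nc1c(Br)ccc(Br)c1C#CCl | intermediate
10 | N-bromosuccinimide | BrN1C(=O)CCC1=O | starting material
11 | 2-[3,6-dibromo-2-(methylsulfonylazanidyl)phenyl]-3-chlorobromiren-1-ium (bromirenium zwitterion, not isolated) | CS(=O)(=O)[N-]c1c(Br)ccc(Br)c1C2=C(Cl)[Br+]2 | intermediate
12 | 3,4,7-tribromo-2-chloro-1-(methylsulfonyl)-1H-indole | CS(=O)(=O)n1c(Cl)c(Br)c2c(Br)ccc(Br)c21 | intermediate
13 | 3,4,7-tribromo-2-chloro-1H-indole | Clc1[nH]c2c(Br)ccc(Br)c2c1Br | target

## Step count and risk

Total step count: 5. Longest linear sequence: 5 steps (1 → 3 → 6 → 9 → 12 → 13).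

**Step 4 (key step, bears the label).**
- What may go wrong: Br+ transfer to the electron-poor chloroalkyne may be slow, so that reversible N-bromination of the sulfonamide or halophilic attack at the alkyne chlorine takes over. The sulfonyl group may also be lost early from the strained product, followed by over-bromination of the freed indole.
- Fallback (known chemistry), from 9 back to 12: Cs2CO3 in DMSO at 60–80 °C should bring about the anionic 5-endo-dig closure to 4,7-dibromo-2-chloro-1-(methylsulfonyl)-1H-indole F1, a known transition-metal-free reaction type for 2-(haloethynyl)- and 2-(gem-dihalovinyl)sulfonanilides. Electrophilic bromination of F1 at C3, its only nucleophilic carbon, with Br2 and NaOAc in AcOH should then give 12. This splits the two bond formations of the key step into two classical operations.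

**Step 1.**
- What may go wrong: substitution may be slow, because the fluoride is flanked by two ortho substituents and the N-nucleophile is weak. The sulfonamide may condense reversibly with the aldehyde, and at forcing temperature the bromide ortho to the formyl group may be displaced.
- Fallback, from 1 back to 3: the small, strong nucleophile azide (NaN3, DMSO, rt) should give 2-azido-3,6-dibromobenzaldehyde F2. Staudinger reduction (PPh3, THF, then H2O, 50 °C) should give 2-amino-3,6-dibromobenzaldehyde F3, and sulfonylation with methanesulfonyl chloride in pyridine should lead to 3.

**Step 2.**
- What may go wrong: the aldehyde may be too weak an electrophile, because the ortho sulfonamide is present as its anion and the carbonyl has two ortho substituents. The alkylidene-carbene stage may also be intercepted by the neighbouring nitrogen instead of undergoing the 1,2-hydrogen shift.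
- Fallback, from 1 back to 6: nitrogen is carried through the homologation as the neutral azide. From 1 by way of 2-azido-3,6-dibromobenzaldehyde F2 as above, reagent 4 with K2CO3 in MeOH should give 2-azido-1,4-dibromo-3-ethynylbenzene F4. Staudinger reduction should give 3,6-dibromo-2-ethynylaniline F5, and mesylation in pyridine should give 6.

**Step 3.**
- What may go wrong: chlorination may occur at the sulfonamide nitrogen instead of the acetylide carbon, the double deprotonation may be incomplete, or the chloroalkyne may ring-close anionically on warming before the quench.
- Fallback, from 3 back to 9, avoiding the terminal alkyne and the dianion: a Ramirez-type dichloro-olefination (PPh3, BrCCl3, MeCN) should give N-[3,6-dibromo-2-(2,2-dichloroethenyl)phenyl]methanesulfonamide F6. Base-induced anti-elimination of HCl (KOtBu, THF, −78 to 0 °C) should give 9. Any ring closure under these conditions would give 4,7-dibromo-2-chloro-1-(methylsulfonyl)-1H-indole F1, which still leads to 12 by the fallback of step 4.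

## Further compounds

F1 | step 4 | 4,7-dibromo-2-chloro-1-(methylsulfonyl)-1H-indole | CS(=O)(=O)n1c(Cl)cc2c(Br)ccc(Br)c21
F2 | step 1 | 2-azido-3,6-dibromobenzaldehyde | [N-]=[N+]=Nc1c(Br)ccc(Br)c1C=O
F3 | step 1 | 2-amino-3,6-dibromobenzaldehyde | Nc1c(Br)ccc(Br)c1C=O
F4 | step 2 | 2-azido-1,4-dibromo-3-ethynylbenzene | [N-]=[N+]=Nc1c(Br)ccc(Br)c1C#C
F5 | step 2 | 3,6-dibromo-2-ethynylaniline | Nc1c(Br)ccc(Br)c1C#C
F6 | step 3 | N-[3,6-dibromo-2-(2,2-dichloroethenyl)phenyl]methanesulfonamide | CS(=O)(=O)Nc1c(Br)ccc(Br)c1C=C(Cl)Cl
A1 | alternative 1 | 4,7-dibromo-1H-indole | Brc1ccc(Br)c2[nH]ccc12
A2 | alternative 1 | 3,4,7-tribromo-1H-indole | Brc1c[nH]c2c(Br)ccc(Br)c12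
A3 | alternative 1 | 3,4,7-tribromo-3-chloro-3H-indole (racemic) | ClC1(Br)C=Nc2c(Br)ccc(Br)c12
A4 | alternative 2 | 4,7-dibromoindoline-2,3-dione | O=C1Nc2c(Br)ccc(Br)c2C1=O
A5 | alternative 2 | 4,7-dibromoindolin-2-one | O=C1Cc2c(Br)ccc(Br)c2N1
A6 | alternative 2 | 4,7-dibromo-2-chloro-1H-indole | Clc1cc2c(Br)ccc(Br)c2[nH]1
A7 | alternative 3 | 1,4-dibromo-2-(2-bromo-2-chloroethenyl)-3-nitrobenzene (E/Z mixture) | [O-][N+](=O)c1c(Br)ccc(Br)c1C=C(Cl)Br
A8 | alternative 3 | 2,4,7-tribromo-2-chloro-2H-indole (racemic) | ClC1(Br)C=C2C(Br)=CC=C(Br)C2=N1
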